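Thursday's flask nearly repeats delta: the same starting complex, with 0.630 M of incoming ligand against delta's 0.70 M. Starting complex takes up incoming ligand and gives off leaving ligand, which can pair with more starting complex to form the idle adduct. The adduct counts as reacted, so the reacted part is the charge less the free starting complex.

| flask | starting complex | incoming ligand | remark | time |
|---|---|---|---|---|
| epsilon | 0.063 M | 0.24 M | run made earlier |  |
| delta | 0.063 M | 0.70 M | run made earlier |  |
| Wednesday's | 0.063 M | 0.160 M |  | 20 min |
| Monday's | 0.063 M | 0.320 M |  | 20 min |
| Thursday's | 0.063 M | 0.630 M |  | 20 min |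

| run | time / min | starting complex / % | complex with one exchanged / % |
|---|---|---|---|
| epsilon | 1.00 | 83.2 | 9.3 |
| epsilon | 3.00 | 60.4 | 23.1 |
| epsilon | 6.00 | 40.4 | 37.7 |
| epsilon | 8.00 | 32.3 | 43.5 |
| epsilon | 12.0 | 22.6 | 52.7 |
| epsilon | 15.0 | 17.9 | 56.1 |
| epsilon | 20.0 | 13.1 | 62.2 |
| delta | 1.50 | 48.2 | 31.3 |
| delta | 2.50 | 33.4 | 42.3 |
| delta | 4.00 | 22.0 | 53.5 |
| delta | 6.00 | 14.4 | 60.9 |
| delta | 8.00 | 9.5 | 65.3 |
| delta | 12.0 | 6.0 | 68.9 |
| delta | 20.0 | 2.6 | 67.5 |

(scatter of a reading: 0.3 percentage points)

- what is said of leaving ligand includes idle adduct
- the numbers in the tables scatter by 0.3 percentage points (one standard deviation)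
- candidate steps: starting complex + incoming ligand -> leaving ligand + complex with one exchanged; complex with one exchanged + incoming ligand -> leaving ligand + complex with two exchanged; complex with two exchanged + incoming ligand -> leaving ligand + complex with three exchanged; leaving ligand + starting complex <-> idle adduct
- what has gone from starting complex into another species counts as reacted, even if it can come back

- part of the starting complex that has reacted at the end, Wednesday's
- part of the starting complex that has reacted at the end, Monday's
- part of the starting complex that has reacted at the end, Thursday's
- what raising the concentration of incoming ligand from its lowest to its highest value here does to the part of the starting complex that has reacted (changes below 5 percentage points count as none) (no change / it falls / it rises)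

While the ligand stays near its charge, the first exchange is pseudo-first-order, and the free fraction should follow one curve against ligand charge times time. Thursday's 756 M·s is its dose, the ligand charge times the time. The readings test this. Epsilon at 12.0 min has dose 173 M·s and holds 22.6 % free, while delta at 4.00 min has dose 168 M·s and holds 22.0 %. Delta ends at dose 840 M·s with 2.6 % free, so Thursday's, with a smaller dose, should end slightly above that.

Interpolating the logarithm of the free part between the readings on either side of each dose gives:

| Flask | Dose | Free | Reacted |
|---|---|---|---|
| Wednesday's | 192 M·s | 20.4 % | 79.6 % |
| Monday's | 384 M·s | 8.33 % | 91.7 % |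
| Thursday's | 756 M·s | 3.20 % | 96.8 % |

The reckoned reacted part thus rises by 17 percentage points across the series. A full first exchange costs Wednesday's incoming ligand 39.4 % of its charge and epsilon's 26.2 %, so Wednesday's figure, read off epsilon's curve, leans high.

The forecast, built on “Growth of the one-exchanged complex against the integral of free starting complex”, gives 77.5 %, 90.5 % and 96.8 %, with the trend: it rises.

The flasks give 78.5 %, 91.0 % and 96.9 %; the trend: it rises, by 18 points.

    starting complex + incoming ligand → leaving ligand + complex with one exchanged (k = 0.437 M⁻¹ min⁻¹)
    complex with one exchanged + incoming ligand → leaving ligand + complex with two exchanged (k = 0.0279 M⁻¹ min⁻¹)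
    complex with two exchanged + incoming ligand → leaving ligand + complex with three exchanged (k = 0.0204 M⁻¹ min⁻¹)
    leaving ligand + starting complex ⇌ idle adduct, settled at all times (K = 46.0 M⁻¹)

Thursday's flask ends with 89 % of its incoming ligand. The neighbour, Wednesday's flask read at 80 min, has dose 768 M·s, close to Thursday's 756 M·s. Delta's curve therefore gives it 96.9 % reacted. That neighbour gives 95.4 % reacted, with 4.6 % of its starting complex free and 61 % of its incoming ligand left.

The data were generated by integration from invented constants; noise was put on by code.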